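**Plan**

- Retrosynthesis: the butenolide (C-12–C-13), the acetate and the C-6 hydroxyl (from C-6–B) are removed as functional-group changes. Then C-5–C-10 and C-6–C-7 are cut together, which opens rings A and B to one acyclic triene. The triene is cut at C-9=C-10 (olefination inside a δ-lactone), at C-1–C-10 (cuprate) and at the C-4 substituents (enolate alkylations).
- Enabling feature: the tetrasubstituted C-8=C-9 bond of ring B lies between C-7 and C-10, where the central bond of a diene ends up after a [4+2] addition. C-5 (H) and C-6 (O) form the dienophile pair, and ring A (C-10, C-1 to C-5) is a six-membered tether from diene terminus C-10 to dienophile carbon C-5.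
- Forward: a γ-lactone from the glutamic acid pool is dialkylated (C-19, then C-18), extended at C-1 and opened to an alkynol. A δ-lactone template fixes the Z tetrasubstituted C-9=C-10 alkene and is opened to the Z-diene. The alkyne becomes a Z-alkenylboronate, and one intramolecular Diels–Alder reaction closes rings A and B. C–B oxidation, acetylation and side-chain coupling finish the route.
- Stereochemistry: C-2 comes from (S)-5-(hydroxymethyl)butyrolactone. C-4 is set by enolate methylation anti to CH2OTr. C-5, C-6 and C-10 are set in the cycloaddition (Z-diene gives the cis fusion, Z-dienophile gives 6α, the face is chosen by C-2 and C-4). The C–B to C–O change is stereoretentive.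

Key step: step 18

Remark: labdane numbering is used for atoms throughout (C-17 = CH3 on C-8, C-18 = CH3 on C-4, C-19 = CH2O on C-4, C-20 = CH3 on C-10, C-11/C-12 = side-chain CH2 groups). The SMILES is read as the cis-fused decalin (2R,4S,5S,6S,10S), with CH3-20, H-5 and C-19 on one face and O-2, O-6 and CH3-18 on the other.

**Route**

Step 1
Reactants: 1 (S)-5-(hydroxymethyl)dihydrofuran-2(3H)-one
Product: 2 (S)-5-[(trityloxy)methyl]dihydrofuran-2(3H)-one
Conditions: TrCl, pyridine, DMAP (cat.), CH2Cl2, 0 °C to rt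
Reagents that add atoms: trityl chloride, ClC(c1ccccc1)(c1ccccc1)c1ccccc1
Why: Selective etherification of the primary alcohol installs the bulky trityl group that later shields one face of the lactone enolate.

Step 2
Reactants: 2 trityl ether lactone
Product: 3 (3S,5S)-3-[(benzyloxy)methyl]-5-[(trityloxy)methyl]dihydrofuran-2(3H)-one (major trans epimer; the C-3 epimer is equally usable)
Conditions: LiN(i-Pr)2 (LDA), THF, −78 °C; then BnOCH2Cl, −78 to −40 °C
Reagents that add atoms: benzyl chloromethyl ether, ClCOCc1ccccc1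
Why: Enolate alkylation of the lithium lactone enolate with the reactive chloromethyl ether introduces C-19 with its oxygen, and the new centre is of no consequence because it is re-enolized in step 3.

Step 3
Reactants: 3 benzyloxymethyl lactone
Product: 4 (3R,5S)-3-[(benzyloxy)methyl]-3-methyl-5-[(trityloxy)methyl]dihydrofuran-2(3H)-one
Conditions: LiN(i-Pr)2 (LDA), THF, −78 °C; then MeI, DMPU, −78 to −30 °C
Reagents that add atoms: iodomethane, CI
Why: The planar α-substituted enolate should be methylated from the face opposite the γ-CH2OTr group (1,3-induction in γ-butyrolactone enolate alkylation), which sets quaternary C-4 with methyl trans and CH2OBn cis to the trityloxymethyl arm.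

Step 4
Reactants: 4 quaternary lactone
Product: 5 (3R,5S)-3-[(benzyloxy)methyl]-5-(hydroxymethyl)-3-methyldihydrofuran-2(3H)-one
Conditions: AcOH/H2O (4:1), 50 °C
Reagents that add atoms: none
Why: Acidolysis of the trityl ether through the trityl cation frees the primary alcohol while the benzyl ether and the γ-lactone persist.

Step 5
Reactants: 5 hydroxymethyl lactone
Product: 6 [(2S,4R)-4-[(benzyloxy)methyl]-4-methyl-5-oxotetrahydrofuran-2-yl]methyl 4-methylbenzenesulfonate
Conditions: TsCl, pyridine, CH2Cl2, 0 °C to rt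
Reagents that add atoms: tosyl chloride, Cc1ccc(cc1)S(Cl)(=O)=O
Why: Sulfonylation of the only hydroxyl turns C-1 into an electrophile.

Step 6
Reactants: 6 tosylate
Product: 7 (3R,5R)-3-[(benzyloxy)methyl]-3-methyl-5-(2-methylprop-2-en-1-yl)dihydrofuran-2(3H)-one
Conditions: isopropenylmagnesium bromide (4 equiv), CuI (2 equiv), THF, −40 to −20 °C
Reagents that add atoms: isopropenylmagnesium bromide, C=C(C)[Mg]Br
Why: SN2 displacement of the primary tosylate by the vinylic organocuprate forms C-1–C-10 without attack on the hindered α-quaternary lactone carbonyl and without touching either stereocentre.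

Step 7
Reactants: 7 methallyl lactone
Product: 8 (3R,5R)-3-[(benzyloxy)methyl]-3-methyl-5-(2-methylprop-2-en-1-yl)tetrahydrofuran-2-ol (mixture of anomers)
Conditions: i-Bu2AlH (1.1 equiv), CH2Cl2, −78 °C; aq. potassium sodium tartrate
Reagents that add atoms: none
Why: Half-reduction of the lactone stops at the lactol because the tetrahedral aluminium alkoxide is stable at −78 °C.

Step 8
Reactants: 8 lactol
Product: 9 (4R,6S)-6-[(benzyloxy)methyl]-2,6-dimethyloct-1-en-7-yn-4-ol
Conditions: dimethyl (1-diazo-2-oxopropyl)phosphonate, K2CO3, MeOH, 0 °C to rt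
Reagents that add atoms: dimethyl (1-diazo-2-oxopropyl)phosphonate, CC(=O)C(=[N+]=[N-])P(=O)(OC)OC
Why: Seyferth–Gilbert homologation under Ohira–Bestmann conditions converts the open hydroxy-aldehyde form of the lactol (a non-enolizable α-quaternary aldehyde) into the terminal alkyne C-5≡C-6 and releases the C-2 hydroxyl.

Step 9
Reactants: 10 triethyl phosphonoacetate; 11 benzyl 2-bromoethyl ether
Product: 12 ethyl 4-(benzyloxy)-2-(diethoxyphosphoryl)butanoate (racemic)
Conditions: NaH, DMF, 0 to 60 °C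
Reagents that add atoms: none
Why: SN2 C-alkylation of the sodium phosphonoacetate anion with the primary bromide attaches the future C-11/C-12 unit.

Step 10
Reactants: 12 phosphono ester
Product: 13 4-(benzyloxy)-2-(diethoxyphosphoryl)butanoic acid (racemic)
Conditions: NaOH (1.05 equiv), EtOH/H2O, 0 °C to rt; then 1 M HCl to pH 2
Reagents that add atoms: sodium hydroxide, [Na+].[OH-]
Why: Saponification cleaves the carboxylic ethyl ester much faster than the phosphonate esters and gives the acid for coupling.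

Step 11
Reactants: 9 alkynol; 13 phosphono acid
Product: 14 (4R,6S)-6-[(benzyloxy)methyl]-2,6-dimethyloct-1-en-7-yn-4-yl 4-(benzyloxy)-2-(diethoxyphosphoryl)butanoate (epimers at the phosphonate carbon)
Conditions: DCC, DMAP (cat.), CH2Cl2, 0 °C to rt
Reagents that add atoms: none
Why: Steglich esterification joins the two fragments at O-2 under neutral conditions that leave alkyne, alkene and phosphonate intact.

Step 12
Reactants: 14 phosphono ester of the alkynol
Product: 16 (4S,6S)-6-[(benzyloxy)methyl]-6-methyl-2-oxooct-7-yn-4-yl 4-(benzyloxy)-2-(diethoxyphosphoryl)butanoate, via vicinal diol 15 (not isolated)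
Conditions: OsO4 (2 mol%), NaIO4 (4 equiv), 2,6-lutidine (2 equiv), dioxane/H2O (3:1), rt
Reagents that add atoms: osmium tetroxide, O=[Os](=O)(=O)=O (delivers the ketone oxygen and is regenerated by sodium periodate, [Na+].[O-]I(=O)(=O)=O)
Why: Lemieux–Johnson cleavage (dihydroxylation then periodate scission) is selective for the 1,1-disubstituted alkene over the terminal alkyne and unveils the C-10 methyl ketone.

Step 13
Reactants: 16 keto phosphonate
Product: 17 (6R)-3-[2-(benzyloxy)ethyl]-6-[(2S)-2-[(benzyloxy)methyl]-2-methylbut-3-yn-1-yl]-4-methyl-5,6-dihydro-2H-pyran-2-one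
Conditions: LiCl, DBU, MeCN, rt
Reagents that add atoms: none
Why: Intramolecular Horner–Wadsworth–Emmons olefination under mild LiCl/amine conditions closes the six-membered lactone, and the ring forces C-8 and C-1 to be cis on the new tetrasubstituted C-9=C-10 bond.

Step 14
Reactants: 17 dihydropyranone
Product: 19 (3Z,6R,8S)-3-[2-(benzyloxy)ethyl]-8-[(benzyloxy)methyl]-2,4,8-trimethyldec-3-en-9-yne-2,6-diol, via methyl ketone 18 (not isolated)
Conditions: MeLi (4 equiv), CeCl3 (4 equiv), THF, −78 to −20 °C; aq. NH4Cl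
Reagents that add atoms: methyllithium, [Li]C
Why: Double 1,2-addition of the weakly basic organocerium reagent opens the lactone to the enone and then to the tertiary allylic alcohol, and the ring-derived Z geometry of C-9=C-10 is kept.

Step 15
Reactants: 19 diol
Product: 20 (3Z,6R,8S)-3-[2-(benzyloxy)ethyl]-8-[(benzyloxy)methyl]-6-[(tert-butyldimethylsilyl)oxy]-2,4,8-trimethyldec-3-en-9-yn-2-ol
Conditions: TBSCl, imidazole, DMF, rt
Reagents that add atoms: tert-butyldimethylsilyl chloride, CC(C)(C)[Si](C)(C)Cl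
Why: Silylation is selective for the secondary C-2 alcohol over the hindered tertiary allylic alcohol.

Step 16
Reactants: 20 tertiary alcohol
Product: 21 {[(3Z,6R,8S)-3-[2-(benzyloxy)ethyl]-8-[(benzyloxy)methyl]-2,4,8-trimethyldeca-1,3-dien-9-yn-6-yl]oxy}(tert-butyl)dimethylsilane
Conditions: Burgess reagent, toluene, 50 °C
Reagents that add atoms: none
Why: syn-Elimination of the tertiary sulfamate ester (Burgess dehydration) can only take a methyl hydrogen, since C-9 carries none, and so gives the isopropenyl group of the Z-diene.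

Step 17
Reactants: 21 dienyne
Product: 22 2-[(1Z,3S,5R,7Z)-8-[2-(benzyloxy)ethyl]-3-[(benzyloxy)methyl]-5-[(tert-butyldimethylsilyl)oxy]-3,7,9-trimethyldeca-1,7,9-trien-1-yl]-4,4,5,5-tetramethyl-1,3,2-dioxaborolane
Conditions: pinacolborane (1.1 equiv), [RhCl(cod)]2 (1.5 mol%), P(i-Pr)3 (6 mol%), Et3N (1 equiv), cyclohexane, rt
Reagents that add atoms: pinacolborane, B1OC(C)(C)C(C)(C)O1
Why: Rhodium-catalysed trans-hydroboration of the terminal alkyne through a rhodium vinylidene places boron cis to the C-4 substituent and gives the Z-alkenylboronate dienophile.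

Step 18
Reactants: 22 Z,Z-triene boronate
Product: 23 (2R,4S,5S,6S,10S)-12,19-bis(benzyloxy)-2-[(tert-butyldimethylsilyl)oxy]-6-(4,4,5,5-tetramethyl-1,3,2-dioxaborolan-2-yl)-13,14,15,16-tetranorlabd-8-ene (cis-fused decalin)
Conditions: toluene (0.01 M, degassed), BHT (cat.), 150 °C, sealed tube
Reagents that add atoms: none
Why: This is a thermal, concerted, suprafacial [4+2] cycloaddition of a 1,3,9-decatriene (intramolecular Diels–Alder reaction) in which the diene C-7=C-8–C-9=C-10 adds across the alkenylboronate C-5=C-6, forming C-5–C-10 and C-6–C-7 and leaving the former central diene bond as the C-8=C-9 alkene. The closest known reaction types are the Diels–Alder reaction of alkenylboronic esters and the intramolecular Diels–Alder reaction of Z-dienes to cis-fused bicycles. Ring A closes as the six-membered tether ring (C-10, C-1, C-2, C-3, C-4, C-5) through the fusion bond and ring B closes as the new cyclohexene in the fused mode, a bridged alternative being out of reach for a four-atom tether. At C-10 and C-5, the tether carbon C-1 sits on the inside (Z) position of the diene terminus and can therefore reach only the exo position of the dienophile, so CH3-20 (outside) and H-5 (endo) become cis, which is the cis ring fusion; at C-6, the Z geometry of the dienophile is transferred, so boron ends up cis to C-4, which is α. The diene face is chosen by C-2 and C-4 through a chair-like tether in which OTBS and CH3-18 are equatorial and only CH2OBn is axial, whereas addition to the other face would place OTBS and CH3-18 axial and syn to CH3-20. The step needs diastereofacial selectivity and must outrun [1,5]-hydrogen shift of the Z-diene, and the chair preference, the Thorpe–Ingold effect of quaternary C-4 and the absence of any other reachable dienophile should secure this.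

Step 19
Reactants: 23 decalin boronate
Product: 24 (2R,4S,5S,6S,10S)-12,19-bis(benzyloxy)-2-[(tert-butyldimethylsilyl)oxy]-13,14,15,16-tetranorlabd-8-en-6-ol
Conditions: H2O2 (30% aq.), NaOH (3 M aq.), THF, 0 °C to rt
Reagents that add atoms: hydrogen peroxide, OO
Why: Oxidation of the C–B bond with alkaline peroxide proceeds by 1,2-migration with retention and delivers the 6α-hydroxyl.

Step 20
Reactants: 24 bis(benzyl ether)
Product: 25 (2R,4S,5S,6S,10S)-2-[(tert-butyldimethylsilyl)oxy]-13,14,15,16-tetranorlabd-8-ene-6,12,19-triol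
Conditions: lithium 4,4'-di-tert-butylbiphenylide (LiDBB), THF, −78 °C; aq. NH4Cl
Reagents that add atoms: none
Why: Reductive cleavage by the arene radical anion removes both benzyl ethers while the isolated tetrasubstituted alkene and the silyl ether are inert.

Step 21
Reactants: 25 triol
Product: 26 (2R,4S,5S,6S,10S)-2-[(tert-butyldimethylsilyl)oxy]-12-iodo-13,14,15,16-tetranorlabd-8-ene-6,19-diol
Conditions: PPh3 (1.2 equiv), I2 (1.2 equiv), imidazole, CH2Cl2, 0 °C
Reagents that add atoms: iodine, II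
Why: Appel-type iodination (alkoxyphosphonium, then SN2 by iodide) should occur only at the unhindered primary C-12 alcohol, since the neopentyl C-19 and the axial C-6 alcohols are too hindered for displacement.

Step 22
Reactants: 26 iodo diol
Product: 27 (2R,4S,5S,6S,10S)-2-[(tert-butyldimethylsilyl)oxy]-6-hydroxy-12-iodo-13,14,15,16-tetranorlabd-8-en-19-yl acetate
Conditions: Ac2O (1.2 equiv), Et3N, DMAP (5 mol%), CH2Cl2, 0 °C
Reagents that add atoms: acetic anhydride, CC(=O)OC(C)=O
Why: Acylation is selective for the primary C-19 alcohol over the hindered axial secondary C-6 alcohol.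

Step 23
Reactants: 27 iodo acetate; 28 4-bromofuran-2(5H)-one
Product: 29 (2R,4S,5S,6S,10S)-19-acetoxy-2-[(tert-butyldimethylsilyl)oxy]-6-hydroxylabda-8,13-dien-15,16-olide
Conditions: NiCl2(MeOCH2CH2OMe) (10 mol%), 4,4'-di-tert-butyl-2,2'-bipyridine (10 mol%), Zn dust (2 equiv), N,N-dimethylacetamide, 25 °C
Reagents that add atoms: none
Why: Nickel-catalysed reductive cross-electrophile coupling of the alkyl iodide with the vinylogous acyl bromide forms C-12–C-13 and tolerates the free hydroxyl, the acetate and the silyl ether.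

Step 24
Reactants: 29 silyl ether
Product: 30 [(1S,3R,4aS,8S,8aS)-3,8-dihydroxy-1,4a,6-trimethyl-5-[2-(5-oxo-2,5-dihydrofuran-3-yl)ethyl]-1,2,3,4,4a,7,8,8a-octahydronaphthalen-1-yl]methyl acetate (CNP0201970.1)
Conditions: HF·pyridine, pyridine/THF, 0 °C to rt
Reagents that add atoms: none
Why: Fluoride cleavage of the secondary silyl ether under buffered conditions spares the acetate and the butenolide.

**Compound list**

1 | (S)-5-(hydroxymethyl)dihydrofuran-2(3H)-one | O=C1CC[C@@H](CO)O1 | starting material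
2 | (S)-5-[(trityloxy)methyl]dihydrofuran-2(3H)-one | O=C1CC[C@@H](COC(c2ccccc2)(c2ccccc2)c2ccccc2)O1 | intermediate
3 | (3S,5S)-3-[(benzyloxy)methyl]-5-[(trityloxy)methyl]dihydrofuran-2(3H)-one (major trans epimer) | O=C1O[C@H](COC(c2ccccc2)(c2ccccc2)c2ccccc2)C[C@H]1COCc1ccccc1 | intermediate
4 | (3R,5S)-3-[(benzyloxy)methyl]-3-methyl-5-[(trityloxy)methyl]dihydrofuran-2(3H)-one | O=C1O[C@H](COC(c2ccccc2)(c2ccccc2)c2ccccc2)C[C@]1(C)COCc1ccccc1 | intermediate
5 | (3R,5S)-3-[(benzyloxy)methyl]-5-(hydroxymethyl)-3-methyldihydrofuran-2(3H)-one | O=C1O[C@H](CO)C[C@]1(C)COCc1ccccc1 | intermediate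
6 | [(2S,4R)-4-[(benzyloxy)methyl]-4-methyl-5-oxotetrahydrofuran-2-yl]methyl 4-methylbenzenesulfonate | O=C1O[C@H](COS(=O)(=O)c2ccc(C)cc2)C[C@]1(C)COCc1ccccc1 | intermediate
7 | (3R,5R)-3-[(benzyloxy)methyl]-3-methyl-5-(2-methylprop-2-en-1-yl)dihydrofuran-2(3H)-one | O=C1O[C@H](CC(C)=C)C[C@]1(C)COCc1ccccc1 | intermediate
8 | (3R,5R)-3-[(benzyloxy)methyl]-3-methyl-5-(2-methylprop-2-en-1-yl)tetrahydrofuran-2-ol (anomers) | OC1O[C@H](CC(C)=C)C[C@]1(C)COCc1ccccc1 | intermediate
9 | (4R,6S)-6-[(benzyloxy)methyl]-2,6-dimethyloct-1-en-7-yn-4-ol | C#C[C@@](C)(COCc1ccccc1)C[C@H](O)CC(C)=C | intermediate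
10 | triethyl phosphonoacetate | CCOC(=O)CP(=O)(OCC)OCC | starting material
11 | benzyl 2-bromoethyl ether | BrCCOCc1ccccc1 | starting material
12 | ethyl 4-(benzyloxy)-2-(diethoxyphosphoryl)butanoate (racemic) | CCOC(=O)C(CCOCc1ccccc1)P(=O)(OCC)OCC | intermediate
13 | 4-(benzyloxy)-2-(diethoxyphosphoryl)butanoic acid (racemic) | OC(=O)C(CCOCc1ccccc1)P(=O)(OCC)OCC | intermediate
14 | (4R,6S)-6-[(benzyloxy)methyl]-2,6-dimethyloct-1-en-7-yn-4-yl 4-(benzyloxy)-2-(diethoxyphosphoryl)butanoate (epimers at the phosphonate carbon) | C#C[C@@](C)(COCc1ccccc1)C[C@H](OC(=O)C(CCOCc1ccccc1)P(=O)(OCC)OCC)CC(C)=C | intermediate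
15 | (4S,6S)-6-[(benzyloxy)methyl]-1,2-dihydroxy-2,6-dimethyloct-7-yn-4-yl 4-(benzyloxy)-2-(diethoxyphosphoryl)butanoate (vicinal diol, C-2 epimers, not isolated) | C#C[C@@](C)(COCc1ccccc1)C[C@H](OC(=O)C(CCOCc1ccccc1)P(=O)(OCC)OCC)CC(C)(O)CO | intermediate
16 | (4S,6S)-6-[(benzyloxy)methyl]-6-methyl-2-oxooct-7-yn-4-yl 4-(benzyloxy)-2-(diethoxyphosphoryl)butanoate | C#C[C@@](C)(COCc1ccccc1)C[C@H](OC(=O)C(CCOCc1ccccc1)P(=O)(OCC)OCC)CC(C)=O | intermediate
17 | (6R)-3-[2-(benzyloxy)ethyl]-6-[(2S)-2-[(benzyloxy)methyl]-2-methylbut-3-yn-1-yl]-4-methyl-5,6-dihydro-2H-pyran-2-one | C#C[C@@](C)(COCc1ccccc1)C[C@H]1CC(C)=C(CCOCc2ccccc2)C(=O)O1 | intermediate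
18 | (3Z,6R,8S)-3-[2-(benzyloxy)ethyl]-8-[(benzyloxy)methyl]-6-hydroxy-4,8-dimethyldec-3-en-9-yn-2-one (methyl ketone, not isolated) | C#C[C@@](C)(COCc1ccccc1)C[C@H](O)C/C(C)=C(/CCOCc1ccccc1)C(C)=O | intermediate
19 | (3Z,6R,8S)-3-[2-(benzyloxy)ethyl]-8-[(benzyloxy)methyl]-2,4,8-trimethyldec-3-en-9-yne-2,6-diol | C#C[C@@](C)(COCc1ccccc1)C[C@H](O)C/C(C)=C(/CCOCc1ccccc1)C(C)(C)O | intermediate
20 | (3Z,6R,8S)-3-[2-(benzyloxy)ethyl]-8-[(benzyloxy)methyl]-6-[(tert-butyldimethylsilyl)oxy]-2,4,8-trimethyldec-3-en-9-yn-2-ol | C#C[C@@](C)(COCc1ccccc1)C[C@H](O[Si](C)(C)C(C)(C)C)C/C(C)=C(/CCOCc1ccccc1)C(C)(C)O | intermediate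
21 | {[(3Z,6R,8S)-3-[2-(benzyloxy)ethyl]-8-[(benzyloxy)methyl]-2,4,8-trimethyldeca-1,3-dien-9-yn-6-yl]oxy}(tert-butyl)dimethylsilane | C#C[C@@](C)(COCc1ccccc1)C[C@H](O[Si](C)(C)C(C)(C)C)C/C(C)=C(/CCOCc1ccccc1)C(C)=C | intermediate
22 | 2-[(1Z,3S,5R,7Z)-8-[2-(benzyloxy)ethyl]-3-[(benzyloxy)methyl]-5-[(tert-butyldimethylsilyl)oxy]-3,7,9-trimethyldeca-1,7,9-trien-1-yl]-4,4,5,5-tetramethyl-1,3,2-dioxaborolane | CC1(C)OB(OC1(C)C)/C=C\[C@@](C)(COCc1ccccc1)C[C@H](O[Si](C)(C)C(C)(C)C)C/C(C)=C(/CCOCc1ccccc1)C(C)=C | intermediate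
23 | (2R,4S,5S,6S,10S)-12,19-bis(benzyloxy)-2-[(tert-butyldimethylsilyl)oxy]-6-(4,4,5,5-tetramethyl-1,3,2-dioxaborolan-2-yl)-13,14,15,16-tetranorlabd-8-ene (cis-fused; CH3-20, H-5, C-19 on one face; O-2, B-6 on the other) | c1ccccc1COC[C@@]1(C)C[C@H](O[Si](C)(C)C(C)(C)C)C[C@]2(C)C(CCOCc3ccccc3)=C(C)C[C@H](B3OC(C)(C)C(C)(C)O3)[C@H]12 | intermediate
24 | (2R,4S,5S,6S,10S)-12,19-bis(benzyloxy)-2-[(tert-butyldimethylsilyl)oxy]-13,14,15,16-tetranorlabd-8-en-6-ol | c1ccccc1COC[C@@]1(C)C[C@H](O[Si](C)(C)C(C)(C)C)C[C@]2(C)C(CCOCc3ccccc3)=C(C)C[C@H](O)[C@H]12 | intermediate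
25 | (2R,4S,5S,6S,10S)-2-[(tert-butyldimethylsilyl)oxy]-13,14,15,16-tetranorlabd-8-ene-6,12,19-triol | OC[C@@]1(C)C[C@H](O[Si](C)(C)C(C)(C)C)C[C@]2(C)C(CCO)=C(C)C[C@H](O)[C@H]12 | intermediate
26 | (2R,4S,5S,6S,10S)-2-[(tert-butyldimethylsilyl)oxy]-12-iodo-13,14,15,16-tetranorlabd-8-ene-6,19-diol | OC[C@@]1(C)C[C@H](O[Si](C)(C)C(C)(C)C)C[C@]2(C)C(CCI)=C(C)C[C@H](O)[C@H]12 | intermediate
27 | (2R,4S,5S,6S,10S)-2-[(tert-butyldimethylsilyl)oxy]-6-hydroxy-12-iodo-13,14,15,16-tetranorlabd-8-en-19-yl acetate | CC(=O)OC[C@@]1(C)C[C@H](O[Si](C)(C)C(C)(C)C)C[C@]2(C)C(CCI)=C(C)C[C@H](O)[C@H]12 | intermediate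
28 | 4-bromofuran-2(5H)-one | O=C1C=C(Br)CO1 | starting material
29 | (2R,4S,5S,6S,10S)-19-acetoxy-2-[(tert-butyldimethylsilyl)oxy]-6-hydroxylabda-8,13-dien-15,16-olide | CC(=O)OC[C@@]1(C)C[C@H](O[Si](C)(C)C(C)(C)C)C[C@]2(C)C(CCC3=CC(=O)OC3)=C(C)C[C@H](O)[C@H]12 | intermediate
30 | [(1S,3R,4aS,8S,8aS)-3,8-dihydroxy-1,4a,6-trimethyl-5-[2-(5-oxo-2,5-dihydrofuran-3-yl)ethyl]-1,2,3,4,4a,7,8,8a-octahydronaphthalen-1-yl]methyl acetate, i.e. (2R,4S,5S,6S,10S)-19-acetoxy-2,6-dihydroxylabda-8,13-dien-15,16-olide | CC(=O)OC[C@@]1(C)C[C@H](O)C[C@]2(C)C(CCC3=CC(=O)OC3)=C(C)C[C@H](O)[C@H]12 | target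

**Step count**

Total: 24 steps (22 in the main line plus 2 for acid 13). Longest linear sequence: 22 steps (steps 1–8 and 11–24).

**Steps most likely to fail**

1. Step 18 (cycloaddition). The cis-disubstituted, weakly activated dienophile may add too slowly, because the exo boron eclipses quaternary C-4 in the transition state. [1,5]-Hydrogen shift of the Z-diene or thermal decomposition could then compete, and the tether might react partly through a boat with loss of facial selectivity. The fallback sets out from 21 and returns at 24. syn-Hydroboration of 21 with pinacolborane under Cp2Zr(H)Cl catalysis should give 2-[(1E,3S,5R,7Z)-8-[2-(benzyloxy)ethyl]-3-[(benzyloxy)methyl]-5-[(tert-butyldimethylsilyl)oxy]-3,7,9-trimethyldeca-1,7,9-trien-1-yl]-4,4,5,5-tetramethyl-1,3,2-dioxaborolane F1, in which boron is trans to C-4 and can sit endo without eclipsing the quaternary carbon. Its intramolecular Diels–Alder reaction (toluene, 130–150 °C) should give the cis-fused 6β-boronate (C-6 epimer of 23) F2. Alkaline peroxide then gives the 6β-alcohol (C-6 epimer of 24) F3, and Dess–Martin periodinane gives the 6-ketone F4. Reduction of F4 with LiBH(s-Bu)3 at −78 °C should occur from the convex β face, the α face being screened by the axial C-10–C-1 bond, and give 24. The ketone must be handled without base to avoid epimerization at C-5.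

2. Step 13 (lactone-forming olefination). Base could expel the carboxylate from the β-acyloxy ketone (E1cB) faster than the α-branched phosphonate anion adds to the methyl ketone. The fallback sets out from 9 and returns at 17. Commercial 4-(benzyloxy)butanoic acid is α-brominated (LDA, 2 equiv; then CBr4) to 4-(benzyloxy)-2-bromobutanoic acid F5. Esterification of 9 with F5 (DCC, DMAP cat.) gives the bromo ester F6, and Lemieux–Johnson cleavage gives the keto bromo ester F7. SmI2 in THF at −78 °C should then effect an intramolecular Reformatsky reaction under neutral conditions to the β-hydroxy δ-lactone F8. Dehydration (SOCl2, pyridine, 0 °C; then DBU to bring the double bond into conjugation) gives 17.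

3. Step 17 (trans-hydroboration). Competing syn-addition (E isomer), hydroboration or isomerization of the diene by rhodium hydride species, or slow vinylidene formation at the neopentyl-type alkyne could erode the Z-boronate. The fallback sets out from 21 and returns at 22. Deprotonation of the alkyne (n-BuLi, THF, −78 °C), borylation with 2-isopropoxy-4,4,5,5-tetramethyl-1,3,2-dioxaborolane and quench with HCl in ether give the alkynylboronate F9. Stoichiometric syn-hydrozirconation with Cp2Zr(H)Cl, followed by protonolysis of the C–Zr bond with water, leaves boron cis to C-4 and gives 22.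

Further compounds
F1 | step 18 | 2-[(1E,3S,5R,7Z)-8-[2-(benzyloxy)ethyl]-3-[(benzyloxy)methyl]-5-[(tert-butyldimethylsilyl)oxy]-3,7,9-trimethyldeca-1,7,9-trien-1-yl]-4,4,5,5-tetramethyl-1,3,2-dioxaborolane | CC1(C)OB(OC1(C)C)/C=C/[C@@](C)(COCc1ccccc1)C[C@H](O[Si](C)(C)C(C)(C)C)C/C(C)=C(/CCOCc1ccccc1)C(C)=C
F2 | step 18 | (2R,4S,5S,6R,10S)-12,19-bis(benzyloxy)-2-[(tert-butyldimethylsilyl)oxy]-6-(4,4,5,5-tetramethyl-1,3,2-dioxaborolan-2-yl)-13,14,15,16-tetranorlabd-8-ene (C-6 epimer of 23) | c1ccccc1COC[C@@]1(C)C[C@H](O[Si](C)(C)C(C)(C)C)C[C@]2(C)C(CCOCc3ccccc3)=C(C)C[C@@H](B3OC(C)(C)C(C)(C)O3)[C@H]12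
F3 | step 18 | (2R,4S,5S,6R,10S)-12,19-bis(benzyloxy)-2-[(tert-butyldimethylsilyl)oxy]-13,14,15,16-tetranorlabd-8-en-6-ol (C-6 epimer of 24) | c1ccccc1COC[C@@]1(C)C[C@H](O[Si](C)(C)C(C)(C)C)C[C@]2(C)C(CCOCc3ccccc3)=C(C)C[C@@H](O)[C@H]12
F4 | step 18 | (2R,4S,5S,10S)-12,19-bis(benzyloxy)-2-[(tert-butyldimethylsilyl)oxy]-13,14,15,16-tetranorlabd-8-en-6-one | c1ccccc1COC[C@@]1(C)C[C@H](O[Si](C)(C)C(C)(C)C)C[C@]2(C)C(CCOCc3ccccc3)=C(C)CC(=O)[C@H]12
F5 | step 13 | 4-(benzyloxy)-2-bromobutanoic acid (racemic) | OC(=O)C(Br)CCOCc1ccccc1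
F6 | step 13 | (4R,6S)-6-[(benzyloxy)methyl]-2,6-dimethyloct-1-en-7-yn-4-yl 4-(benzyloxy)-2-bromobutanoate | C#C[C@@](C)(COCc1ccccc1)C[C@H](OC(=O)C(Br)CCOCc1ccccc1)CC(C)=C
F7 | step 13 | (4S,6S)-6-[(benzyloxy)methyl]-6-methyl-2-oxooct-7-yn-4-yl 4-(benzyloxy)-2-bromobutanoate | C#C[C@@](C)(COCc1ccccc1)C[C@H](OC(=O)C(Br)CCOCc1ccccc1)CC(C)=O
F8 | step 13 | (6S)-3-[2-(benzyloxy)ethyl]-6-[(2S)-2-[(benzyloxy)methyl]-2-methylbut-3-yn-1-yl]-4-hydroxy-4-methyltetrahydro-2H-pyran-2-one (mixture at C-3 and C-4) | C#C[C@@](C)(COCc1ccccc1)C[C@H]1CC(C)(O)C(CCOCc2ccccc2)C(=O)O1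
F9 | step 17 | 2-[(3S,5R,7Z)-8-[2-(benzyloxy)ethyl]-3-[(benzyloxy)methyl]-5-[(tert-butyldimethylsilyl)oxy]-3,7,9-trimethyldeca-7,9-dien-1-yn-1-yl]-4,4,5,5-tetramethyl-1,3,2-dioxaborolane | CC1(C)OB(OC1(C)C)C#C[C@@](C)(COCc1ccccc1)C[C@H](O[Si](C)(C)C(C)(C)C)C/C(C)=C(/CCOCc1ccccc1)C(C)=C
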